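## The problem

The target is the isovanillate ester of a cis-fused bicyclo[5.4.0]undecene diol. The numbering used throughout is: C1 and C6 are the ring-fusion CH carbons, C1 beside the CMe2 carbon C11 and C6 beside the methyl carbinol carbon C7; C2=C3 is the ring alkene with the methyl on C3; C4 carries the ester oxygen; C5 is the ring CH2; C8 to C10 are the CH2 groups between C7 and C11; ring A is the cyclohexene and ring B the seven-membered ring. Both fusion carbons carry a fully substituted neighbour in ring B (C11 on C1, C7 on C6), so ring B cannot be closed anywhere by an unhindered bond formation. There are four stereocentres: C1 (S), C6 (R), C7 (S) and C4 (R). C1, C6 and C7 are contiguous and can be relayed from one another through a rigid intermediate, whereas C4 is remote and must be set by the facial bias of ring A (oxygen trans to C7, as in the carvone/carveol series). The groups that limit the chemistry are the tertiary C7 alcohol, the ionisable allylic ester and the free phenol. The C7 oxygen is the most restrictive: it lies β to any carbonyl at C5, which invites elimination or retro-aldol cleavage. The feature that makes a short construction possible is that C1, C6 and C11 are the cyclopropane of (+)-3-carene lacking only the C6–C11 bond, while C7 to C10 with the C7 methyl and oxygen are the atoms of 2-methylfuran. All fifteen carbons of the terpene part therefore exist in two commercial compounds, and only C10–C11 and C6–C7 have to be made. The price is that the ring-forming step needs an acceptor at C5, whereas the target has its oxygen at C4 and its alkene at C2=C3, so ring A must be reorganised afterwards without ever enolising a C5 ketone towards C6.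

## Retrosynthesis

**Ester.** The acyl–O bond at C4 is cut first, giving the allylic alcohol 15 and the phenol-protected acid 18 (from isovanillic acid 16), with silyl ester 19 as the last intermediate before target 20. This keeps the ionisable allylic ester and the phenol out of every reductive and oxidative step. The forward reaction only has to acylate a secondary allylic hydroxyl beside a tertiary one.

**C4 carbinol and C2=C3 alkene.** The unit C4(OH)–C3(Me)=C2 of 15 is the product of a Wharton transposition of epoxy ketone 13, itself the epoxide of the carvone-type enone 12. This cut is preferred to base isomerisation of a 3,4-epoxide or to a singlet-oxygen ene reaction because the alkene position is fixed by the mechanism and not by a choice between ring and methyl hydrogens. The C4 configuration is set by hydroperoxide addition anti to the C6 substituent, as in carvone.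

**C2 carbonyl.** Enone 12 is traced to the trisubstituted alkene 10 by removing the C2 oxygen. The forward SeO2 oxidation is asked to attack the ring CH2 on the more substituted end of the alkene, which is its normal preference.

**C5 oxygen.** Alkene 10 is traced to allylic acetate 9 and diol 8 by returning an oxygen to C5. That oxygen is the remnant of the acceptor the ring-forming step requires. Forward, a palladium-catalysed hydride displacement must remove it without moving the alkene.

**Ring B saturation and the C10–H bond.** Diol 8 comes from cycloheptene 7, and 7 from the oxygen-bridged enone 5 by re-forming the C10–O bond. The bridge serves as the protecting group of the C7 oxygen and as the element that carries stereochemistry from C1 to C7. Forward, the ketone must be reduced before anything else, and the C10–O bond, not the C7–O bond, must be cleaved.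

**Key disconnection.** In 5 the bonds C10–C11 and C6–C7 are cut, giving (1S,6R)-3-caren-5-one 2 and 2-methylfuran 3. Two rings, two skeletal bonds and three stereocentres are removed at once, and what remains is one commercial compound and one compound a single step away. Alternative cuts of ring B form only one bond at a hindered centre. The forward reaction must open the acylcyclopropane at C6–C11 and return C6 to the methyl-bearing furan carbon.

**Chiral pool.** Enone 2 is traced to (+)-3-carene 1 by removing the C5 carbonyl. Carene supplies C1 in the correct absolute configuration.

## Roads not taken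

**Alternative 1:** Ring A is cut at C1–C6 by a retro-Ireland–Claisen step. Forward, the silyl ketene acetal of δ-lactone A1 rearranges [3,3] through a boat, C6 bonding to C1 as the C3–O bond breaks, to give acid A2.
- Merits: A2 already has the C2=C3 alkene, the C4 silyl ether and the cis C1/C6 relationship, so ring A needs no later redox adjustment. In this respect the road is better than the chosen plan, which spends six steps on that adjustment.
- Weak points: A1 must first be built with a quaternary carbinol carbon and a defined C3/C4 relationship over many linear steps. Ring B is still open, and its closure at C7 has to create the tertiary carbinol next to C6 in a seven-membered ring with no rigid element to direct it.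
- Comparison: the chosen plan sets against it that ring B and three stereocentres arise in one step from two commercial compounds, with C7 controlled by a bridge.

**Alternative 2:** Ring B is cut at C1–C6 and ring A at C2=C3. Forward, an amine catalyst converts the aldehyde of linalool-derived chain A3 into an enamine that adds through C1 to the enone β-carbon C6; the ethyl ketone then condenses onto C2 to give enone silyl ether A4.
- Merits: A4 carries the C4 ketone and the C2=C3 alkene exactly where the target needs them, so only reduction, esterification and desilylation remain. If the bicyclisation works, this is the shortest endgame of all and better than the chosen plan.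
- Weak points: the Michael step must close a seven-membered ring onto a β-carbon flanked by the fully substituted C7. The relative configuration of C1/C6 to C7 depends on matching of catalyst and substrate, and A3 itself needs a multi-step chain extension at both ends of linalool.
- Comparison: the chosen plan sets against it an intramolecular, strain-driven ring closure in which C7 is fixed geometrically.

**Alternative 3:** Ring B is cut at C8–C9 and C1–C11. Forward, Rh2(S-DOSP)4 decomposes vinyldiazoacetate A5; the carbenoid cyclopropanates the silyl enol ether alkene of diene A6, and the cis-divinylcyclopropane undergoes Cope rearrangement to cycloheptadiene A7.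
- Merits: this is the best-precedented seven-ring construction of the four and it is catalytic and asymmetric. The chosen key step has no direct precedent, and here this road is clearly stronger.
- Weak points: A7 has an ester at C9 that must be excised, lacks both the C3 and the C7 methyl groups, and sets only C1. The Cope step must form the quaternary C11 from a doubly methylated vinyl terminus, and the ring A pattern still has to be built from a ketal.
- Comparison: the chosen plan sets against its lack of precedent that no carbon has to be added or removed afterwards and that C1 comes from the chiral pool.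

Key step: step 2

Assumption: the C5 carbinol centre of 6 to 9 is transient; it is drawn as the epimer expected from hydride delivery to the face of H6, and either epimer serves the route.

## Route

Step 1
Reactants: 1 (+)-3-carene
Product: 2 (1S,6R)-3-caren-5-one
Conditions: CrO3, 3,5-dimethylpyrazole, CH2Cl2, −20 °C
Reagents that add atoms: chromium trioxide, O=[Cr](=O)=O
Why: Allylic oxidation by the CrO3–3,5-dimethylpyrazole complex (hexavalent chromium) takes the ring CH2 beside the unsubstituted alkene carbon and leaves the cyclopropane and both stereocentres untouched.

Step 2
Reactants: 2 (1S,6R)-3-caren-5-one; 3 2-methylfuran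
Product: 5 oxygen-bridged tricyclic enone, via titanium dienolate furanium zwitterion 4 (not isolated)
Conditions: TiCl4 (1.2 equiv), 2-methylfuran (3 equiv), CH2Cl2, −78 °C; aq NaHCO3 quench at −78 °C
Reagents that add atoms: none
Why: Proposed new method: TiCl4 binds the enone oxygen and heterolyses the cyclopropane bond C6–C11, which overlaps the carbonyl π system, to a tertiary C11 cation and a titanium dienolate at C6; the free α-carbon of 2-methylfuran adds to C11 (C10–C11) to give zwitterion 4, and C6 then attacks the methyl-bearing oxocarbenium carbon C7. The closest known reaction types are the Lewis-acid formal (4+3) and (3+2) annulations of donor–acceptor cyclopropanes with dienes and the (4+3) cycloadditions of oxyallyl cations with furans. The C6–C7 bond closes ring B in a 7-(enolexo)-exo-trig mode and, in the same event, the oxygen-bridged six-membered ring in a 6-(enolexo)-endo-trig mode. C10 is set in the furan addition and only has to be cis to C7 across the bridge, which the one-atom oxygen bridge enforces. C6 is set by least motion: C11 stays on the enolate face it occupied in the cyclopropane, so the three-atom tether returns C7 to that face and the fusion is cis, under control of the fixed C1 centre. C7 is set by a closed, synclinal transition state in which the oxocarbenium oxygen lies over the titanium-bound enolate oxygen on C5 (Coulombic contact within the zwitterion), which puts the bridge syn to C5 and the C7 methyl on the face of H6. The step needs attack at C7 and not at C9 (the (3+2) mode) and closure faster than proton loss from C10 (rearomatisation); the positive charge of the 2H-furanium ion is largest at C7, and the base-free medium at −78 °C denies the C10 proton an acceptor. The cold neutral quench also protects 5, whose C6–H is antiperiplanar to the C7–O bond, from β-elimination.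

Step 3
Reactants: 5 oxygen-bridged tricyclic enone
Product: 7 cycloheptene diol, via bridged allylic alcohol 6 (not isolated)
Conditions: i-Bu2AlH (1.1 equiv), PhMe, −78 °C; then Ni(cod)2 (10 mol %), i-Bu2AlH (2.5 equiv), PhMe, 0 to 60 °C; aq potassium sodium tartrate
Reagents that add atoms: none
Why: i-Bu2AlH first reduces the enone carbonyl 1,2 under non-basic conditions, removing the ketone whose C6 enolate would expel the C7 oxygen. Zerovalent nickel then catalyses exo hydroalumination of the strained C8=C9 bond with aluminium at C9, remote from the bridgehead methyl, and syn β-alkoxide elimination cleaves C10–O (nickel-catalysed hydroalumination and ring opening of oxabicyclic alkenes). The new C5 centre is transient.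

Step 4
Reactants: 7 cycloheptene diol
Product: 8 diol with saturated ring B
Conditions: H2 (1 atm), RhCl(PPh3)3 (5 mol %), PhH–EtOH, rt
Reagents that add atoms: none
Why: Homogeneous hydrogenation with RhCl(PPh3)3 reduces the cis-disubstituted C9=C10 alkene and leaves the trisubstituted C3=C4 alkene; no stereocentre is formed.

Step 5
Reactants: 8 diol with saturated ring B
Product: 9 C5 allylic acetate
Conditions: Ac2O (1.2 equiv), pyridine, DMAP (cat.), CH2Cl2, 0 °C to rt
Reagents that add atoms: acetic anhydride, CC(=O)OC(C)=O
Why: DMAP-catalysed acetylation takes the secondary allylic hydroxyl and leaves the hindered tertiary C7 hydroxyl free.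

Step 6
Reactants: 9 C5 allylic acetate
Product: 10 C5-deoxygenated alkenol
Conditions: Pd(PPh3)4 (5 mol %), LiBHEt3, THF, 0 °C to rt
Reagents that add atoms: none
Why: Zerovalent palladium ionises the allylic acetate from the face opposite the leaving group, and hydride from LiBHEt3 goes to the less substituted allyl terminus C5, which keeps the trisubstituted C3=C4 alkene (palladium-catalysed hydride reduction of allylic acetates). C5 ceases to be a stereocentre.

Step 7
Reactants: 10 C5-deoxygenated alkenol
Product: 12 C2 enone, via allylic alcohol 11 (not isolated)
Conditions: SeO2 (0.5 equiv), t-BuOOH, CH2Cl2, rt; then Dess–Martin periodinane, NaHCO3, CH2Cl2, 0 °C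
Reagents that add atoms: selenium dioxide, O=[Se]=O; tert-butyl hydroperoxide, CC(C)(C)OO
Why: Allylic hydroxylation with SeO2 (ene reaction at C4, then [2,3] shift) places oxygen on the ring CH2 at the more substituted end of the alkene, C2, and returns the alkene to C3=C4. Oxidation of the crude alcohol converges on the carvone-type enone and erases the C2 carbinol configuration.

Step 8
Reactants: 12 C2 enone
Product: 13 epoxy ketone
Conditions: H2O2 (30 % aq), NaOH (0.2 equiv), MeOH, 0 °C
Reagents that add atoms: hydrogen peroxide, OO
Why: In this Weitz–Scheffer epoxidation hydroperoxide adds to C4 anti to the C6 substituent (C7), as it adds anti to the isopropenyl group of carvone. The epoxide oxygen thus lands on the face of H6, and C3 and C4 are set with C4 in the target configuration. Short, cold exposure to catalytic base should spare the hindered C1–H.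

Step 9
Reactants: 13 epoxy ketone
Product: 15 allylic alcohol, via epoxy hydrazone 14 (not isolated)
Conditions: N2H4·H2O, AcOH (cat.), MeOH, 0 °C to rt
Reagents that add atoms: none
Why: In the Wharton transposition the epoxy hydrazone loses N2, moving the alkene to C2=C3 and leaving the C4 oxygen with its configuration; carvone oxide gives trans-carveol in the same way.

Step 10
Reactants: 16 isovanillic acid
Product: 18 3-(tert-butyldimethylsilyloxy)-4-methoxybenzoic acid, via bis-silyl derivative 17 (not isolated)
Conditions: TBSCl (2.2 equiv), imidazole, DMF, rt; then AcOH–THF–H2O, rt
Reagents that add atoms: tert-butyldimethylsilyl chloride, CC(C)(C)[Si](C)(C)Cl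
Why: Phenol and acid are both silylated, and the labile silyl ester is then hydrolysed selectively, the standard protection of hydroxybenzoic acids.

Step 11
Reactants: 15 allylic alcohol; 18 3-(tert-butyldimethylsilyloxy)-4-methoxybenzoic acid
Product: 19 silyl-protected ester
Conditions: EDC·HCl, DMAP, CH2Cl2, 0 °C to rt
Reagents that add atoms: none
Why: Steglich esterification acylates the secondary allylic C4 hydroxyl with retention; the tertiary C7 hydroxyl does not react under carbodiimide/DMAP conditions.

Step 12
Reactants: 19 silyl-protected ester
Product: 20 target CNP0210711.3
Conditions: Bu4NF, AcOH, THF, 0 °C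
Reagents that add atoms: none
Why: Fluoride cleaves the aryl silyl ether quickly at 0 °C, and acetic acid buffers the phenoxide so that the allylic benzoate and the tertiary alcohol are untouched.

## Compound list

1 | (+)-3-carene | CC1=CC[C@@H]2[C@H](C1)C2(C)C | starting material
2 | (1S,6R)-3-caren-5-one (4,7,7-trimethylbicyclo[4.1.0]hept-3-en-2-one with the cyclopropane configuration of 1) | CC1=CC(=O)[C@@H]2[C@H](C1)C2(C)C | intermediate
3 | 2-methylfuran | Cc1ccco1 | starting material
4 | titanium dienolate furanium zwitterion (C10–C11 formed, C6–C7 still open) | CC1=CC(O[Ti-](Cl)(Cl)(Cl)Cl)=C[C@H](C1)C(C)(C)[C@H]2C=CC(C)=[O+]2 | intermediate (not isolated)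
5 | oxygen-bridged tricyclic enone: ring A cyclohexenone (C5 ketone, C3=C4) cis-fused at C1–C6 to an 8-oxabicyclo[3.2.1]oct-6-ene (oxygen bridging C7 and C10, syn to C5; C8=C9) | CC1=CC(=O)[C@@H]2[C@H](C1)C(C)(C)[C@H]3C=C[C@]2(C)O3 | intermediate
6 | bridged allylic alcohol (C5 carbinol, bridge intact) | CC1=C[C@@H](O)[C@@H]2[C@H](C1)C(C)(C)[C@H]3C=C[C@]2(C)O3 | intermediate (not isolated)
7 | cycloheptene diol (C5 and C7 hydroxyls, C3=C4 and C9=C10 alkenes) | CC1=C[C@@H](O)[C@@H]2[C@H](C1)C(C)(C)C=CC[C@]2(C)O | intermediate
8 | diol with saturated ring B (C5 and C7 hydroxyls, C3=C4) | CC1=C[C@@H](O)[C@@H]2[C@H](C1)C(C)(C)CCC[C@]2(C)O | intermediate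
9 | C5 allylic acetate of 8 | CC1=C[C@@H](OC(C)=O)[C@@H]2[C@H](C1)C(C)(C)CCC[C@]2(C)O | intermediate
10 | C5-deoxygenated alkenol (C3=C4, C7 hydroxyl) | CC1=CC[C@@H]2[C@H](C1)C(C)(C)CCC[C@]2(C)O | intermediate
11 | C2 allylic alcohol (hydroxyl on the face of H1, C3=C4) | CC1=CC[C@@H]2[C@H]([C@@H]1O)C(C)(C)CCC[C@]2(C)O | intermediate (not isolated)
12 | C2 enone (C2 ketone, C3=C4, C7 hydroxyl) | CC1=CC[C@@H]2[C@H](C1=O)C(C)(C)CCC[C@]2(C)O | intermediate
13 | epoxy ketone (C2 ketone, 3,4-epoxide on the face of H6) | C[C@@]12O[C@@H]1C[C@@H]3[C@H](C2=O)C(C)(C)CCC[C@]3(C)O | intermediate
14 | epoxy hydrazone of 13 | C[C@@]12O[C@@H]1C[C@@H]3[C@H](C2=NN)C(C)(C)CCC[C@]3(C)O | intermediate (not isolated)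
15 | allylic alcohol (C4 R carbinol, C2=C3, C7 hydroxyl) | O[C@@H]1C[C@@H]2[C@H](C=C1C)C(C)(C)CCC[C@]2(C)O | intermediate
16 | isovanillic acid | COc1ccc(C(=O)O)cc1O | starting material
17 | bis-silyl derivative of 16 (silyl ester and aryl silyl ether) | COc1ccc(C(=O)O[Si](C)(C)C(C)(C)C)cc1O[Si](C)(C)C(C)(C)C | intermediate (not isolated)
18 | 3-(tert-butyldimethylsilyloxy)-4-methoxybenzoic acid | COc1ccc(C(=O)O)cc1O[Si](C)(C)C(C)(C)C | intermediate
19 | silyl-protected ester (C4 ester of 15 with 18) | COc1ccc(C(=O)O[C@@H]2C[C@@H]3[C@H](C=C2C)C(C)(C)CCC[C@]3(C)O)cc1O[Si](C)(C)C(C)(C)C | intermediate
20 | target CNP0210711.3 (C1 S, C4 R, C6 R, C7 S) | COc1ccc(C(=O)O[C@@H]2C[C@@H]3[C@H](C=C2C)C(C)(C)CCC[C@]3(C)O)cc1O | target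

## Step count and least certain steps

Total step count: 12. Longest linear sequence: 11 steps (steps 1 to 9, 11 and 12); step 10 is the one-step side branch.

**Step 2 (key step, proposed new method).**
- What may go wrong: proton loss from C10 of zwitterion 4 (rearomatisation to the alkylated furan) may outrun C6–C7 closure. Closure may occur at C9 in the (3+2) mode. Closure through an open transition state would place the bridge anti to ring A. The product may also suffer β-elimination of the C7 oxygen on warming.
- Fallback with known chemistry, giving up the oxygen bridge: it sets out from 2.
  - The same TiCl4 ionisation is run with allyltrimethylsilane, a Hosomi–Sakurai capture of the tertiary cation, to give allyl enone F1.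
  - Cross-metathesis with methyl vinyl ketone under the second-generation Grubbs catalyst gives bis-enone F2.
  - Conjugate reduction of the acyclic enone with [(Ph3P)CuH]6 gives diketone F3.
  - Intramolecular aldol addition of the ring A α′-lithium enolate (LiN(SiMe3)2, THF, −78 °C) to the methyl ketone forms C6–C7 and gives hydroxy enone F4.
  - Reduction with NaBH4/CeCl3·7H2O rejoins the route at 8.
- Cost of the fallback: C6 and C7 then rest on an aldol addition that is not expected to be selective, and the isomers would have to be separated.

**Step 3.**
- What may go wrong: aluminium may be placed at C8, so that the C7–O bond is cleaved instead of C10–O. The catalytic cycle may also stall on the hindered alkene in the presence of the aluminium alkoxide.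
- Fallback: 5 is reduced separately with NaBH4/CeCl3·7H2O and 6 is isolated. Stoichiometric, uncatalysed hydroboration with 9-borabicyclo[3.3.1]nonane (exo face, boron at the carbon remote from the bridgehead methyl) gives alkylborane F5. BF3·OEt2 then induces syn β-alkoxy elimination, which cleaves C10–O and returns to 7.

**Step 6.**
- What may go wrong: hydride may be delivered to the tertiary terminus C3, giving the C4=C5 isomer, or the acetate carbonyl may simply be reduced, regenerating 8.
- Fallback: electron-transfer cleavage of acetate 9 with Li in EtNH2 at −78 °C; the allyl anion is protonated at the less substituted terminus and 10 is reached directly. This fallback makes no new compound (F0).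

**Step 7.**
- What may go wrong: poor site selectivity (oxidation of the C3 methyl instead of C2) and over-oxidation.
- Fallback: from 10, a Schenck ene reaction (O2, light, tetraphenylporphyrin, CH2Cl2) places oxygen directly on C4 with the alkene shifting to C2=C3, giving allylic hydroperoxide F6. Reduction with PPh3 rejoins the route at 15 and bypasses 11 to 14. The isomer with an exocyclic alkene is the expected companion and would have to be separated.

**Step 9 (with the ketone stage of step 8).**
- What may go wrong: slow hydrazone formation at the hindered C2 ketone, and erosion of the cis ring fusion by epimerisation at C1, which is α to that ketone under hydroxide or hydrazine.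
- Fallback without a carbonyl at C2: it sets out from 11, isolated from step 7 before the Dess–Martin oxidation.
  - VO(acac)2/t-BuOOH epoxidation directed by the C2 hydroxyl gives epoxy alcohol F7.
  - PhOC(S)Cl with pyridine gives thionocarbonate F8.
  - Bu3SnH with AIBN generates the C2 radical, which opens the epoxide to the C4 alkoxy radical and, after hydrogen transfer, gives 15.

## Further compounds

F1 | step 2 | allyl enone | CC1=CC(=O)C[C@H](C1)C(C)(C)CC=C
F2 | step 2 | bis-enone | CC1=CC(=O)C[C@H](C1)C(C)(C)C/C=C/C(C)=O
F3 | step 2 | diketone | CC1=CC(=O)C[C@H](C1)C(C)(C)CCCC(C)=O
F4 | step 2 | hydroxy enone | CC1=CC(=O)[C@@H]2[C@H](C1)C(C)(C)CCC[C@]2(C)O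
F5 | step 3 | alkylborane | CC1=C[C@@H](O)[C@@H]2[C@H](C1)C(C)(C)[C@H]3[C@H](B4C5CCCC4CCC5)C[C@]2(C)O3
F0 | step 6 | none | none
F6 | step 7 | allylic hydroperoxide | OO[C@@H]1C[C@@H]2[C@H](C=C1C)C(C)(C)CCC[C@]2(C)O
F7 | step 9 | epoxy alcohol | C[C@@]12O[C@@H]1C[C@@H]3[C@H]([C@@H]2O)C(C)(C)CCC[C@]3(C)O
F8 | step 9 | thionocarbonate | C[C@@]12O[C@@H]1C[C@@H]3[C@H]([C@@H]2OC(=S)Oc4ccccc4)C(C)(C)CCC[C@]3(C)O
A1 | alternative 1 | δ-lactone with the C3 methyl, the (E)-alkenyl chain and the C4 silyl ether (alkenyl cis to the silyloxy group) | C[C@]1(/C=C/C(C)(C)CCCOCc2ccc(OC)cc2)OC(=O)CC[C@H]1O[Si](C)(C)C(C)(C)C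
A2 | alternative 1 | ring A carboxylic acid | CC(C)(C)[Si](C)(C)O[C@@H]1C[C@@H](C(=O)O)[C@H](C=C1C)C(C)(C)CCCOCc2ccc(OC)cc2
A3 | alternative 2 | linalool-derived keto aldehyde chain | CCC(=O)/C=C/[C@@](C)(O[Si](CC)(CC)CC)CCCC(C)(C)CC=O
A4 | alternative 2 | cis-fused bicyclic enone silyl ether | O=C1C[C@@H]2[C@H](C=C1C)C(C)(C)CCC[C@]2(C)O[Si](CC)(CC)CC
A5 | alternative 3 | methyl 2-diazo-4-methylpent-3-enoate | COC(=O)C(=[N+]=[N-])C=C(C)C
A6 | alternative 3 | 8-[1-(tert-butyldimethylsilyloxy)vinyl]-1,4-dioxaspiro[4.5]dec-7-ene | C=C(O[Si](C)(C)C(C)(C)C)C1=CCCC2(C1)OCCO2
A7 | alternative 3 | bicyclic cycloheptadiene ester | COC(=O)C1=CC(C)(C)[C@H]2CCC3(OCCO3)CC2=C(O[Si](C)(C)C(C)(C)C)C1
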